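The dawn run has the charges of birch, and at 20.0 h it read 34.8 % of over-reaction product. Birch therefore starts from that reading, and the question is how much the slower additions take away from it.

| flask | substrate | reagent | remark | time |
|---|---|---|---|---|
| dawn | 0.10 M | 0.50 M | run made earlier |  |
| noon | 0.10 M | 0.70 M | run made earlier |  |
| autumn | 0.10 M | 1.1 M | run made earlier |  |
| oak | 0.10 M | 0.500 M (in portions, 2, over 8.0 h) | first portion at the start, last at 8.0 h | 20 h |
| cedar | 0.10 M | 0.500 M (fed, over 8.0 h) | all else is in the flask from the start; the feed brings no volume worth counting | 20 h |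
| birch | 0.10 M | 0.500 M | everything together at the start | 20 h |
| alder | 0.10 M (fed, over 8.0 h) | 0.500 M | all else is in the flask from the start; the feed brings no volume worth counting | 20 h |

| run | time / h | over-reaction product / % | target / % |
|---|---|---|---|
| dawn | 3.00 | 3.2 | 10.0 |
| dawn | 6.00 | 8.7 | 12.6 |
| dawn | 10.0 | 16.2 | 12.5 |
| dawn | 12.0 | 20.8 | 11.6 |
| dawn | 15.0 | 26.7 | 11.1 |
| dawn | 20.0 | 34.8 | 10.1 |
| noon | 3.00 | 5.5 | 10.2 |
| noon | 6.00 | 12.8 | 11.6 |
| noon | 10.0 | 23.0 | 11.0 |
| noon | 12.0 | 28.1 | 9.6 |
| noon | 15.0 | 34.5 | 8.5 |
| noon | 20.0 | 43.7 | 7.3 |
| autumn | 1.50 | 3.0 | 7.8 |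
| autumn | 2.50 | 6.8 | 9.9 |
| autumn | 4.00 | 11.8 | 10.3 |
| autumn | 8.00 | 27.1 | 7.9 |
| autumn | 12.0 | 38.0 | 6.5 |
| autumn | 20.0 | 54.0 | 5.1 |

(standard deviation of a reading: 0.5 percentage points)

- which flask leads in amount of over-reaction product, in percent of the substrate charged ("all alike" within 1.5 percentage points) (oak / cedar / birch / alder / all alike)
- how much over-reaction product is there at the end, in percent of the substrate charged: oak
- how much over-reaction product is there at the end, in percent of the substrate charged: cedar
- how much over-reaction product is there at the end, in percent of the substrate charged: birch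
- how much over-reaction product is there at the end, in percent of the substrate charged: alder

- the earlier runs were read with a standard deviation of 0.5 percentage points

Percent made bends with time, so the reckoning here uses the fraction left, the share of the substrate charged that is not yet over-reaction product. Late in dawn its logarithm falls with a loss constant, a pseudo-first-order constant, read as 0.0251 h⁻¹. Noon reads 0.0313 h⁻¹, and autumn from 12.0 h on reads 0.0373 h⁻¹. These are 1.25 and 1.49 times dawn's, while the square root of the reagent ratio gives 1.18 and 1.48, so the constant is taken to follow the root of [reagent].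

But dawn's line, run back, reaches zero loss at 2.96 h and not at the start, so that delay is kept. Oak has been given 0.250 M of reagent until 8.0 h, which in this reckoning costs it 2.34 h of loss time and gives 30.9 %. Cedar's ramp has a mean root 0.667 of the final one, which costs 2.67 h and gives 30.3 %. Alder's substrate arrives on average at 4.00 h, which gives 27.9 %.

One objection remains: noon's delay of 1.65 h is shorter than dawn's, so oak and cedar, which start with less reagent, should be delayed longer. Their figures may therefore stand too high. A lower figure for oak widens the reckoned lead of birch, which stands at 3.9 points over oak against a margin of 1.5 points, so this reckoning commits to birch.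

The forecast also names birch, saying “Birch repeats dawn”, with 35 % there, 31 % for oak, 31.5 % for cedar and 28.7 % for alder. It puts cedar above oak, where the reckoning here puts cedar below.

Birch ends at 35.1 %, oak at 29.8 %, cedar at 28.4 % and alder at 28.4 %, so birch leads, as forecast, by 5.3 points over oak.

    reagent + target → over-reaction product (k = 0.360 L mol⁻¹ h⁻¹)
    substrate ⇌ dormant form (K = 1.00, k = 0.180 h⁻¹)
    substrate + reagent → target, rate k3*[substrate]*[reagent]^0.5 (k = 0.0830 L⁰·⁵ mol⁻⁰·⁵ h⁻¹)

The neighbour of birch charged with 0.40 M of substrate has 1.25 equiv of reagent, and its reagent falls to 44.7 % of its charge by 20.0 h. Its mean root, taken from start and end, is 0.871 of birch's, reckoned the same way up to 20.0 h, so the loss constant is scaled by that factor and the fraction left gives 31.1 %. That neighbour holds 27.8 % of the substrate charged as over-reaction product at 20.0 h.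

The data come from a simulation for an exercise.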